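# Proposed total synthesis of cryptomerin A by a late thermal chromone annulation onto free phloroglucinol

Compound numbers refer to the list after step 8; the target is 18.

## Analysis of the target

Cryptomerin A (18, C31H20O10) is a biflavone whose two flavone units are joined through oxygen. The apigenin half consists of benzo ring A (C4a–C8a), pyranone ring C (O1, C2–C4) and the 1,4-phenylene ring B (C1'–C6'). The acacetin half consists of benzo ring D (C4a''–C8a''), pyranone ring F and the 4-methoxyphenyl ring E (C1'''–C6'''), and the link is the diaryl ether C4'–O–C6''. There is no stereocentre, so every problem is one of regiochemistry and chemoselectivity. Ring D is the crowded part: it carries oxygen on C5'', C6'', C7'' and C8a'' and has a single C–H (C8''). Its ether oxygen lies between two hydroxyls, so the ether must be made at a hindered oxygen and the 6''-O linkage must be told from the isomeric 8''-O linkage. The sensitive groups are the four phenols, the one methyl ether on C4''' that has to outlast every deprotection, and the diaryl ether itself. Once O5''–H and O7''–H are free, base can shift the para-acylated aryl group to a neighbouring oxygen (Smiles type) and strong acid can open and reclose ring F (Wessely–Moser type), so the late steps must be neutral. The strategy rests on ring A: it has the bare phloroglucinol pattern (OH on C5 and C7, H on C6 and C8) and is fused to ring C only through C4a–C4 and C8a–O1–C2. Since the three C–H positions and the three hydroxyls of phloroglucinol 15 are equivalent, ring C can be annulated onto free 15 in the last step with no protecting group and no regiochemical choice.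

## Retrosynthetic reasoning

**18 to 14 and 15.** The bonds C4a–C4 and O1–C2 of ring C are cut. This is the only cut that releases a commercial, symmetric, unprotected fragment (15) and takes ring A away whole. A cut at the diaryl ether would instead leave two complete flavones to be joined at a hindered oxygen in the presence of four phenols. The gain is convergence and a last step without protecting groups. The forward reaction has to acylate 15 once at carbon with the ester carbon of keto ester 14, close the pyranone and not the isomeric coumarin, and leave the phenols and C8'' of 14 alone.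

**14 to 13.** The two O–H bonds on C5'' and C7'' are traced back to benzyl ethers. The ether formation and the enolate chemistry before this point use base, and free hydroxyls next to the ether oxygen could then attack C4' and move the aryl group. Benzyl is chosen because it falls off under neutral hydrogenolysis, which leaves the C4''' methyl ether untouched. The forward step must remove both benzyl groups without reducing the aryl ketone or the C2''=C3'' bond.

**13 to 11 and 12.** The bond between the methylene carbon (future C3) and the ester carbonyl (future C4) is cut. The C2–C3–C4 unit of ring C is thereby assembled from the acetyl group of 11 (C2 and C3) and the carbonyl carbon of carbonate 12 (C4). The forward reaction is a Claisen condensation of the methyl ketone enolate.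

**11 to 9 and 10.** The C4'–O bond of the diaryl ether is cut, and the oxygen stays on ring D as the phenol of 9. The cut is made on this side because C4' is para to the acetyl group and is therefore open to addition–elimination, whereas C6'' lies on an electron-rich, doubly flanked ring. The acetyl group of 10 serves twice, first as the activating group and then as the source of C2 and C3. The forward step asks a phenoxide with two ortho substituents to attack.

**9 to 7, then 7 to 5 and 6.** Ring F is opened at O1''–C2'' with adjustment of the oxidation level, which leads to chalcone 7. The C2''=C3'' bond of 7 is then cut to acetophenone 5 and aldehyde 6. Aldehyde 6 brings ring E with the C4''' methoxy group already in place, so this methyl ether never has to be made selectively. In the forward direction only the hydroxyl ortho to the carbonyl can close the ring, which leaves the other hydroxyl free as the C6'' phenol.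

**5 to 3.** The C–O bond on the future C6'' is cut. This step decides between the 6''-O and the 8''-O linkage. In 3 the one free hydroxyl is the one that becomes O1'', and the carbon para to it is the future C6''. A para-selective phenol hydroxylation (Elbs oxidation, through aryl sulfate 4) therefore places the oxygen correctly.

**3 to 1 and 2.** The two benzyl–oxygen bonds are cut. Acetophenone 1 is commercial and already holds the phloroglucinol pattern of ring D together with the C4a''–C4'' bond and C3''. Its hydroxyl chelated to the carbonyl resists alkylation, so two equivalents of 2 give 3 directly.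

## Alternatives that were turned down

**Alternative 1:** Ring B is not bought but made. The disconnection cuts the two ring-B bonds C2'–C3' and C4'–C5'. In the forward key step the electron-poor pyranone methyl coumalate A1 and the electron-rich aryl ethynyl ether A2 undergo an inverse-demand [4+2] cycloaddition, and the bridged lactone aromatises by decarboxylation to the para-aryloxybenzoate A3.
- *For:* the reaction is neutral and polarity-matched, and it makes the hindered diaryl ether without a crowded phenoxide and without any base that could move the aryl group. On this point it is at least as good as step 5 of the chosen route.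
- *Against:* A2 has to be prepared from the same kind of doubly flanked phenol that the chosen route arylates in one step, and ynol ethers take several steps and are fragile. A3 also leaves nearly everything still to do: ring D must be desilylated and acylated, ring F closed, ring E attached, and the ester turned into rings C and A.
- *Comparison:* the key step is spent on the one ring that is available for nothing as compound 10. The chosen route buys ring B and places its key step last, where it joins two finished halves.

**Alternative 2:** Ring D is built by cycloaddition. The disconnection cuts C8''–C8a'' and C4a''–C5''. In the forward key step the bis(silyloxy) diene A4 adds with its methylene end to C8a'' and with its ketene acetal carbon to C4a'' of the sulfinylpyranone A5. Elimination of the sulfinyl group and of the acetal alkoxy group, with desilylation, aromatises the new ring to ester A6.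
- *For:* the most demanding ring arrives with all four oxygens and the aryl ether already in place, the regiochemistry follows from the polarity of the diene, and the phenols emerge free. On protecting-group economy, and in avoiding the modest Elbs step, this is stronger than steps 1 to 5 of the chosen route.
- *Against:* A4 is a tetrasubstituted, hydrolytically labile ketene acetal with an aryloxy group on its internal carbon, which also hinders the s-cis conformer. The reacting double bond of A5 belongs to a cross-conjugated pyranone with some aromatic character, and A5 needs its own synthesis. A6 is still only an ester, so rings C and A remain to be made, most naturally by the same final annulation after homologation to 14.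
- *Comparison:* this alternative replaces the early steps and not the key step, and it spreads risk over two delicate partners. The chosen route reaches 14 by textbook reactions and keeps the risk in one place.

**Alternative 3:** The acyl group and the ring oxygen are put onto ring D through an aryne. The disconnection cuts C8a''–O1'' and C4a''–C4''. In the forward key step fluoride releases a trioxygenated benzyne from the silyl triflate A7. The propiolic acid A8 adds through oxygen at C8a'', the aryl anion attacks the acyl carbon, and the ortho-hydroxyaryl ynone A9 results. A later 6-endo closure would give ring F.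
- *For:* two bonds are made in one step, and the benzyloxy group on C5'' polarises the aryne in the right sense, so the regiochemistry is predictable. For ring F alone it is as short as the aldol and oxidative cyclisation of the chosen route.
- *Against:* A7 is a hexasubstituted benzene whose preparation from the hindered diaryl ether phenol is long. A8 is prone to decarboxylation, A9 is a Michael acceptor in a fluoride medium, and 5-exo closure to an aurone competes with the 6-endo mode. The acetal must afterwards be unmasked and the whole apigenin half still built.
- *Comparison:* the step count is higher and the risk is compounded before the second flavone is even started. The chosen route fixes the same regiochemistry with one para-selective oxidation of a commercial acetophenone.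

Key step: step 8

Remark: the β-keto esters 13 and 14 and the diketone 17 are drawn as keto forms although each will be partly enolised, and the commercial monohydrate of 1 is dried before use.

## Route

Step 1
Reactants: 1 1-(2,4,6-trihydroxyphenyl)ethanone; 2 benzyl bromide
Product: 3 1-[2,4-bis(benzyloxy)-6-hydroxyphenyl]ethanone
Conditions: 2 (2.05 equiv), K2CO3 (2.2 equiv), DMF, rt
Reagents that add atoms: none
Why: Williamson etherification; the hydroxyl that is hydrogen-bonded to the acetyl carbonyl is the least acidic and least nucleophilic, so two equivalents of 2 should alkylate the para hydroxyl and one ortho hydroxyl and leave the chelated one, which later becomes O1'' of ring F.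

Step 2
Reactants: 3 1-[2,4-bis(benzyloxy)-6-hydroxyphenyl]ethanone
Product: 5 1-[2,4-bis(benzyloxy)-3,6-dihydroxyphenyl]ethanone, via aryl sulfate potassium salt 4 (not isolated)
Conditions: K2S2O8 (1.1 equiv), aq NaOH, pyridine, 15–20 °C; then aq HCl, 70 °C
Reagents that add atoms: potassium peroxodisulfate, [K+].[K+].[O-]S(=O)(=O)OOS(=O)(=O)[O-]
Why: Elbs persulfate oxidation; the phenolate of 3 attacks a peroxide oxygen through the carbon para to its free hydroxyl to give aryl sulfate 4, whose S–O bond is then hydrolysed by warm dilute acid. The new oxygen lands on the carbon that becomes C6'', which fixes the 6''-O linkage, and unreacted 3 should be recoverable.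

Step 3
Reactants: 5 1-[2,4-bis(benzyloxy)-3,6-dihydroxyphenyl]ethanone; 6 4-methoxybenzaldehyde
Product: 7 (E)-1-[2,4-bis(benzyloxy)-3,6-dihydroxyphenyl]-3-(4-methoxyphenyl)prop-2-en-1-one
Conditions: 6 (1.2 equiv), KOH, EtOH–H2O, rt, Ar (degassed); then aq HCl
Reagents that add atoms: none
Why: Claisen–Schmidt condensation; the acetyl group is the only enolisable carbonyl and 6 cannot enolise, and E1cB dehydration of the aldol gives the conjugated E-enone. Oxygen is excluded because the dianion of the hydroquinone is easily oxidised.

Step 4
Reactants: 7 (E)-1-[2,4-bis(benzyloxy)-3,6-dihydroxyphenyl]-3-(4-methoxyphenyl)prop-2-en-1-one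
Product: 9 5,7-bis(benzyloxy)-6-hydroxy-2-(4-methoxyphenyl)-4H-chromen-4-one, via racemic flavanone 8 (not isolated)
Conditions: I2 (10 mol %), DMSO, 120 °C
Reagents that add atoms: none
Why: Oxidative cyclisation of a 2'-hydroxychalcone; the chelated hydroxyl adds to the enone (6-endo-trig oxa-Michael) to flavanone 8, α-iodination and loss of HI give the flavone, and the sulfoxide reoxidises HI to I2. Only the hydroxyl ortho to the carbonyl can reach the β-carbon, so the other one stays free as the C6'' phenol.

Step 5
Reactants: 9 5,7-bis(benzyloxy)-6-hydroxy-2-(4-methoxyphenyl)-4H-chromen-4-one; 10 4'-fluoroacetophenone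
Product: 11 6-(4-acetylphenoxy)-5,7-bis(benzyloxy)-2-(4-methoxyphenyl)-4H-chromen-4-one
Conditions: 10 (1.5 equiv), K2CO3 (2 equiv), DMF, 110 °C, N2
Reagents that add atoms: none
Why: Nucleophilic aromatic substitution by addition–elimination; the phenoxide of 9 displaces fluoride para to the acetyl group of 10 through a Meisenheimer intermediate. The two flanking benzyloxy groups make the phenoxide electron-rich, and because O5'' and O7'' are capped no Smiles-type aryl shift to a neighbouring oxygen is possible.

Step 6
Reactants: 11 6-(4-acetylphenoxy)-5,7-bis(benzyloxy)-2-(4-methoxyphenyl)-4H-chromen-4-one; 12 diethyl carbonate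
Product: 13 ethyl 3-(4-{[5,7-bis(benzyloxy)-2-(4-methoxyphenyl)-4-oxo-4H-chromen-6-yl]oxy}phenyl)-3-oxopropanoate
Conditions: NaH (3 equiv), 12 (5 equiv), THF, reflux; then AcOH
Reagents that add atoms: none
Why: Claisen condensation of a methyl ketone enolate with a carbonate ester; the product is drawn off as its stabilised sodium enolate, which drives the equilibrium. The vinylic C3''–H of the flavone is far too weakly acidic to compete.

Step 7
Reactants: 13 ethyl 3-(4-{[5,7-bis(benzyloxy)-2-(4-methoxyphenyl)-4-oxo-4H-chromen-6-yl]oxy}phenyl)-3-oxopropanoate
Product: 14 ethyl 3-[4-({5,7-dihydroxy-2-(4-methoxyphenyl)-4-oxo-4H-chromen-6-yl}oxy)phenyl]-3-oxopropanoate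
Conditions: H2 (1 atm), 10% Pd/C, EtOAc–THF, rt
Reagents that add atoms: none
Why: Hydrogenolysis of aryl benzyl ethers over palladium on carbon; the methyl ether, the diaryl ether, the ester and the conjugated carbonyl groups should survive at 1 atm if the reaction is stopped after uptake of two equivalents of hydrogen. The medium is neutral, so the freed O5''–H and O7''–H cannot trigger aryl migration.

Step 8
Reactants: 14 ethyl 3-[4-({5,7-dihydroxy-2-(4-methoxyphenyl)-4-oxo-4H-chromen-6-yl}oxy)phenyl]-3-oxopropanoate; 15 phloroglucinol
Product: 18 cryptomerin A, via aroylketene 16 (not isolated), via ortho-hydroxyaryl diketone 17 (not isolated)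
Conditions: 15 (5 equiv, anhydrous), Ph2O, 240 °C, Ar sweep
Reagents that add atoms: none
Why: On heating, 14 should lose its ester alcohol through a six-membered transition state to give aroylketene 16, the acylating species of the Mentzer thermal pyrone synthesis, which is the known route from phloroglucinol and ethyl aroylacetates to 5,7-dihydroxyflavones. Phenol 15 captures 16 either at oxygen, giving an aryl ester that returns the ketene at this temperature, or at carbon, and C-acylation is the sink because the new ketone of 17 is held by two flanking hydrogen bonds; this makes the C4a–C4 bond. An ortho hydroxyl of 17 then adds to the aryl ketone carbonyl (6-exo-trig) and the hemiketal loses water, which makes O1–C2 and closes ring C as the aromatic 4-pyranone. No stereocentre is formed. Regiochemistry on 15 needs no control, since its three C–H positions and its three hydroxyls are equivalent. The chromone has to win over the 4-arylcoumarin: without a protic or Lewis acid the aryl ketone is not activated for Pechmann-type attack by the ring carbon, so it is the ester carbon that ends on ring A. The nucleophilic sites of 14 itself must stay out: C8'' lies on a ring deactivated by conjugation with C4''=O, O5''–H is chelated, and an ester formed at O7'' is reversible, while the fivefold excess of 15 makes it the preferred trap. The argon sweep removes the alcohol and the water, which would otherwise hydrolyse 16 and lead to decarboxylation.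

## Compound list

1 | 1-(2,4,6-trihydroxyphenyl)ethanone (2',4',6'-trihydroxyacetophenone) | CC(=O)c1c(O)cc(O)cc1O | starting material
2 | benzyl bromide | BrCc1ccccc1 | starting material
3 | 1-[2,4-bis(benzyloxy)-6-hydroxyphenyl]ethanone | CC(=O)c1c(O)cc(OCc2ccccc2)cc1OCc1ccccc1 | intermediate
4 | potassium 3-acetyl-2,6-bis(benzyloxy)-4-hydroxyphenyl sulfate | CC(=O)c1c(O)cc(OCc2ccccc2)c(OS(=O)(=O)[O-])c1OCc1ccccc1.[K+] | intermediate
5 | 1-[2,4-bis(benzyloxy)-3,6-dihydroxyphenyl]ethanone | CC(=O)c1c(O)cc(OCc2ccccc2)c(O)c1OCc1ccccc1 | intermediate
6 | 4-methoxybenzaldehyde | COc1ccc(C=O)cc1 | starting material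
7 | (E)-1-[2,4-bis(benzyloxy)-3,6-dihydroxyphenyl]-3-(4-methoxyphenyl)prop-2-en-1-one | COc1ccc(/C=C/C(=O)c2c(O)cc(OCc3ccccc3)c(O)c2OCc2ccccc2)cc1 | intermediate
8 | racemic 5,7-bis(benzyloxy)-6-hydroxy-2-(4-methoxyphenyl)-2,3-dihydro-4H-chromen-4-one | COc1ccc(C2CC(=O)c3c(OCc4ccccc4)c(O)c(OCc4ccccc4)cc3O2)cc1 | intermediate
9 | 5,7-bis(benzyloxy)-6-hydroxy-2-(4-methoxyphenyl)-4H-chromen-4-one | COc1ccc(-c2cc(=O)c3c(OCc4ccccc4)c(O)c(OCc4ccccc4)cc3o2)cc1 | intermediate
10 | 4'-fluoroacetophenone | CC(=O)c1ccc(F)cc1 | starting material
11 | 6-(4-acetylphenoxy)-5,7-bis(benzyloxy)-2-(4-methoxyphenyl)-4H-chromen-4-one | COc1ccc(-c2cc(=O)c3c(OCc4ccccc4)c(Oc4ccc(C(C)=O)cc4)c(OCc4ccccc4)cc3o2)cc1 | intermediate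
12 | diethyl carbonate | CCOC(=O)OCC | starting material
13 | ethyl 3-(4-{[5,7-bis(benzyloxy)-2-(4-methoxyphenyl)-4-oxo-4H-chromen-6-yl]oxy}phenyl)-3-oxopropanoate | CCOC(=O)CC(=O)c1ccc(Oc2c(OCc3ccccc3)cc3oc(-c4ccc(OC)cc4)cc(=O)c3c2OCc2ccccc2)cc1 | intermediate
14 | ethyl 3-[4-({5,7-dihydroxy-2-(4-methoxyphenyl)-4-oxo-4H-chromen-6-yl}oxy)phenyl]-3-oxopropanoate | CCOC(=O)CC(=O)c1ccc(Oc2c(O)cc3oc(-c4ccc(OC)cc4)cc(=O)c3c2O)cc1 | intermediate
15 | phloroglucinol (benzene-1,3,5-triol) | Oc1cc(O)cc(O)c1 | starting material
16 | 3-[4-({5,7-dihydroxy-2-(4-methoxyphenyl)-4-oxo-4H-chromen-6-yl}oxy)phenyl]-3-oxoprop-1-en-1-one (aroylketene) | O=C=CC(=O)c1ccc(Oc2c(O)cc3oc(-c4ccc(OC)cc4)cc(=O)c3c2O)cc1 | intermediate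
17 | 1-[4-({5,7-dihydroxy-2-(4-methoxyphenyl)-4-oxo-4H-chromen-6-yl}oxy)phenyl]-3-(2,4,6-trihydroxyphenyl)propane-1,3-dione | O=C(CC(=O)c1c(O)cc(O)cc1O)c1ccc(Oc2c(O)cc3oc(-c4ccc(OC)cc4)cc(=O)c3c2O)cc1 | intermediate
18 | cryptomerin A | COc1ccc(-c2cc(=O)c3c(O)c(Oc4ccc(-c5cc(=O)c6c(O)cc(O)cc6o5)cc4)c(O)cc3o2)cc1 | target

## Step count and risk

Total step count: 8. Longest linear sequence: 8 steps (1 to 18); compounds 2, 6, 10, 12 and 15 are bought.

**Step 8 (key step).** Three processes are the likely failures at 240 °C.
- Self-condensation of 14: the ketene is trapped by O7''–H or C8'' of a second molecule in place of 15.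
- Hydrolysis of the ketene by the water released in the cyclodehydration, followed by decarboxylation to the methyl ketone.
- Thermal migration of the diaryl ether, or closure in the coumarin sense.

Fallback: ring C is built by the classical chalcone route, setting out from 9 and reusing 3.
- Phenol 9 is arylated with 4-fluorobenzaldehyde (K2CO3, DMF, 90 °C) to 4-{[5,7-bis(benzyloxy)-2-(4-methoxyphenyl)-4-oxo-4H-chromen-6-yl]oxy}benzaldehyde F1.
- Claisen–Schmidt condensation of F1 with acetophenone 3 (KOH, EtOH–THF, rt) should give (E)-1-[2,4-bis(benzyloxy)-6-hydroxyphenyl]-3-(4-{[5,7-bis(benzyloxy)-2-(4-methoxyphenyl)-4-oxo-4H-chromen-6-yl]oxy}phenyl)prop-2-en-1-one F2.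
- Oxidative cyclisation (I2 catalyst, DMSO, 120 °C) closes ring C to 5,7-bis(benzyloxy)-6-{4-[5,7-bis(benzyloxy)-4-oxo-4H-chromen-2-yl]phenoxy}-2-(4-methoxyphenyl)-4H-chromen-4-one F3.
- Hydrogenolysis (H2, Pd/C) removes the four benzyl groups and returns to the route at 18.

**Step 2.** The Elbs oxidation is expected to stop at partial conversion. The lipophilic phenolate of 3 is poorly soluble in the aqueous base, the peroxodisulfate decomposes in competition, and the hydroquinone product can be oxidised further. Acid hydrolysis of the sulfate may also begin to cleave the benzyl ether next to the acetyl group.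

Fallback: setting out from 3, oxidation with potassium nitrosodisulfonate ON(SO3K)2 in buffered aqueous acetone (Teuber oxidation of a phenol with a free para position) should give 2-acetyl-3,5-bis(benzyloxy)cyclohexa-2,5-diene-1,4-dione F4. Reduction of F4 with Na2S2O4 in a two-phase mixture returns to the route at 5.

**Step 4.** The electron-rich hydroquinone of 7 may be oxidised to the quinone before it cyclises. The HI formed in the cycle may remove the acid-labile benzyl group on O5'', and the one free ring position may be iodinated.

Fallback: a Baker–Venkataraman sequence in which the hydroquinone oxygen stays acylated, setting out from 5.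
- Acylation with 4-methoxybenzoyl chloride (2.2 equiv, Et3N, DMAP, CH2Cl2) gives 2-acetyl-3,5-bis(benzyloxy)-1,4-phenylene bis(4-methoxybenzoate) F5.
- LiN(SiMe3)2 in THF from −78 °C to rt moves the ortho aroyl group to carbon and gives 2,6-bis(benzyloxy)-4-hydroxy-3-[3-(4-methoxyphenyl)-3-oxopropanoyl]phenyl 4-methoxybenzoate F6.
- Cyclodehydration with catalytic p-toluenesulfonic acid in refluxing toluene gives 5,7-bis(benzyloxy)-2-(4-methoxyphenyl)-4-oxo-4H-chromen-6-yl 4-methoxybenzoate F7.
- Methanolysis of the remaining ester (K2CO3, MeOH–THF, rt) returns to the route at 9.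

**Step 5.** Attack of the doubly ortho-substituted phenoxide may be slow. Base-induced self-condensation of 10 and slow degradation of the flavone in hot basic DMF could then take over.

Fallback: setting out from 9, an oxidative copper-mediated O-arylation (Chan–Lam coupling) with (4-acetylphenyl)boronic acid, Cu(OAc)2 (divalent copper), pyridine and 4 Å sieves in CH2Cl2 under air at rt forms the same C4'–O bond and returns at 11. No new compound is made (F0).

**Step 7.** Over-reduction is the risk: hydrogenolysis of the benzylic ketone of the keto ester, or saturation of the C2''=C3'' bond, if the debenzylation of the hindered ethers is slow.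

Fallback: setting out from 13, Lewis-acid debenzylation with BCl3 and pentamethylbenzene as cation scavenger in CH2Cl2 at −78 °C returns at 14. The unchelated C4''' methyl ether is not cleaved at this temperature, and no new compound is made (F0).

## Further compounds

F1 | step 8 | 4-{[5,7-bis(benzyloxy)-2-(4-methoxyphenyl)-4-oxo-4H-chromen-6-yl]oxy}benzaldehyde | COc1ccc(-c2cc(=O)c3c(OCc4ccccc4)c(Oc4ccc(C=O)cc4)c(OCc4ccccc4)cc3o2)cc1
F2 | step 8 | (E)-1-[2,4-bis(benzyloxy)-6-hydroxyphenyl]-3-(4-{[5,7-bis(benzyloxy)-2-(4-methoxyphenyl)-4-oxo-4H-chromen-6-yl]oxy}phenyl)prop-2-en-1-one | COc1ccc(-c2cc(=O)c3c(OCc4ccccc4)c(Oc4ccc(/C=C/C(=O)c5c(O)cc(OCc6ccccc6)cc5OCc5ccccc5)cc4)c(OCc4ccccc4)cc3o2)cc1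
F3 | step 8 | 5,7-bis(benzyloxy)-6-{4-[5,7-bis(benzyloxy)-4-oxo-4H-chromen-2-yl]phenoxy}-2-(4-methoxyphenyl)-4H-chromen-4-one | COc1ccc(-c2cc(=O)c3c(OCc4ccccc4)c(Oc4ccc(-c5cc(=O)c6c(OCc7ccccc7)cc(OCc7ccccc7)cc6o5)cc4)c(OCc4ccccc4)cc3o2)cc1
F4 | step 2 | 2-acetyl-3,5-bis(benzyloxy)cyclohexa-2,5-diene-1,4-dione | CC(=O)C1=C(OCc2ccccc2)C(=O)C(OCc2ccccc2)=CC1=O
F5 | step 4 | 2-acetyl-3,5-bis(benzyloxy)-1,4-phenylene bis(4-methoxybenzoate) | CC(=O)c1c(OC(=O)c2ccc(OC)cc2)cc(OCc2ccccc2)c(OC(=O)c2ccc(OC)cc2)c1OCc1ccccc1
F6 | step 4 | 2,6-bis(benzyloxy)-4-hydroxy-3-[3-(4-methoxyphenyl)-3-oxopropanoyl]phenyl 4-methoxybenzoate | COc1ccc(C(=O)CC(=O)c2c(O)cc(OCc3ccccc3)c(OC(=O)c3ccc(OC)cc3)c2OCc2ccccc2)cc1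
F7 | step 4 | 5,7-bis(benzyloxy)-2-(4-methoxyphenyl)-4-oxo-4H-chromen-6-yl 4-methoxybenzoate | COc1ccc(-c2cc(=O)c3c(OCc4ccccc4)c(OC(=O)c4ccc(OC)cc4)c(OCc4ccccc4)cc3o2)cc1
F0 | step 5 | none | none
F0 | step 7 | none | none
A1 | alternative 1 | methyl coumalate (methyl 2-oxo-2H-pyran-5-carboxylate) | COC(=O)c1ccc(=O)oc1
A2 | alternative 1 | 1,3-bis(benzyloxy)-2-(ethynyloxy)-5-[(triisopropylsilyl)oxy]benzene | C#COc1c(OCc2ccccc2)cc(O[Si](C(C)C)(C(C)C)C(C)C)cc1OCc1ccccc1
A3 | alternative 1 | methyl 4-{2,6-bis(benzyloxy)-4-[(triisopropylsilyl)oxy]phenoxy}benzoate | COC(=O)c1ccc(Oc2c(OCc3ccccc3)cc(O[Si](C(C)C)(C(C)C)C(C)C)cc2OCc2ccccc2)cc1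
A4 | alternative 2 | methyl 4-{[1-methoxy-1,3-bis(trimethylsilyloxy)buta-1,3-dien-2-yl]oxy}benzoate | COC(=O)c1ccc(OC(C(=C)O[Si](C)(C)C)=C(OC)O[Si](C)(C)C)cc1
A5 | alternative 2 | 2-(4-methoxyphenyl)-5-(phenylsulfinyl)-4H-pyran-4-one (racemic sulfoxide) | COc1ccc(-c2cc(=O)c(S(=O)c3ccccc3)co2)cc1
A6 | alternative 2 | methyl 4-{[5,7-dihydroxy-2-(4-methoxyphenyl)-4-oxo-4H-chromen-6-yl]oxy}benzoate | COC(=O)c1ccc(Oc2c(O)cc3oc(-c4ccc(OC)cc4)cc(=O)c3c2O)cc1
A7 | alternative 3 | 3,5-bis(benzyloxy)-4-[4-(1,3-dioxolan-2-yl)phenoxy]-2-(trimethylsilyl)phenyl trifluoromethanesulfonate | C[Si](C)(C)c1c(OS(=O)(=O)C(F)(F)F)cc(OCc2ccccc2)c(Oc2ccc(C3OCCO3)cc2)c1OCc1ccccc1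
A8 | alternative 3 | 3-(4-methoxyphenyl)propiolic acid | COc1ccc(C#CC(=O)O)cc1
A9 | alternative 3 | 1-{2-hydroxy-4,6-bis(benzyloxy)-5-[4-(1,3-dioxolan-2-yl)phenoxy]phenyl}-3-(4-methoxyphenyl)prop-2-yn-1-one | COc1ccc(C#CC(=O)c2c(O)cc(OCc3ccccc3)c(Oc3ccc(C4OCCO4)cc3)c2OCc2ccccc2)cc1
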